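**Retrosynthetic overview**
- Last bond made: C(=O)–Cα of the enone, by adding 2,4-dihydroxybenzaldehyde as an acyl anion equivalent (acyl–Rh(III) hydride) across the terminal alkyne of the chroman fragment.
- The alkyne comes from an aryl aldehyde by one-carbon homologation; the C3 carbinol comes from a Jacobsen epoxide of a 2,2-dimethyl-2H-chromene, opened by hydride at C4.
- The chromene comes from an aryl 1,1-dimethylpropargyl ether (Claisen/oxa-6π), made from 3,4-dihydroxybenzaldehyde and 3-chloro-3-methylbut-1-yne.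
- Ring order: both benzene rings are bought; the pyran ring is the only ring formed (step 2). The one protecting group goes on in the step 1 pot and comes off in step 5.

Assumption: the (S,S)-Jacobsen catalyst is taken to give the (3S,4S)-epoxide, by analogy with 6-substituted 2,2-dimethylchromenes; if the sense is opposite, the (R,R)-catalyst is used.

**Step 1**
Reactants: 1 3,4-dihydroxybenzaldehyde; 2 3-chloro-3-methylbut-1-yne
Product: 4 5-formyl-2-[(2-methylbut-3-yn-2-yl)oxy]phenyl N,N-diethylcarbamate, via mono-propargyl ether 3 (not isolated)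
Conditions: K2CO3 (1.1 equiv), KI (20 mol%), CuI (5 mol%), DMF, 40 °C; then Et2NCOCl, K2CO3, 50 °C
Reagents that add atoms: N,N-diethylcarbamoyl chloride, CCN(CC)C(Cl)=O
Why: The 4-OH (para to CHO, pKa about 7.5) is ionised selectively and undergoes Cu-catalysed propargylic O-alkylation with the tertiary chloride 2, after which the remaining 3-OH is capped in the same pot by O-carbamoylation so that no free phenol sits next to the alkyne in step 2 or meets the oxidant in step 4.

**Step 2**
Reactants: 4 5-formyl-2-[(2-methylbut-3-yn-2-yl)oxy]phenyl N,N-diethylcarbamate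
Product: 7 6-formyl-2,2-dimethyl-2H-chromen-8-yl N,N-diethylcarbamate, via ortho-allenylphenol 5 (not isolated), via ortho-quinone methide 6 (not isolated)
Conditions: 1,2-dichlorobenzene, 180 °C
Reagents that add atoms: none
Why: Thermal aromatic propargyl Claisen rearrangement to the only free ortho position gives ortho-allenylphenol 5, whose 1,5-H shift gives ortho-quinone methide 6, and oxa-6π electrocyclisation then closes the 2,2-dimethyl-2H-pyran ring.

**Step 3**
Reactants: 7 6-formyl-2,2-dimethyl-2H-chromen-8-yl N,N-diethylcarbamate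
Product: 8 6-ethynyl-2,2-dimethyl-2H-chromen-8-yl N,N-diethylcarbamate
Conditions: Bestmann–Ohira reagent, K2CO3, MeOH, 0 °C to rt
Reagents that add atoms: dimethyl (1-diazo-2-oxopropyl)phosphonate, CC(=O)C(=[N+]=[N-])P(=O)(OC)OC
Why: Seyferth–Gilbert homologation with the Bestmann–Ohira reagent converts the aryl aldehyde into the terminal alkyne under conditions that leave the chromene and the aryl N,N-dialkylcarbamate untouched.

**Step 4**
Reactants: 8 6-ethynyl-2,2-dimethyl-2H-chromen-8-yl N,N-diethylcarbamate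
Product: 9 (3S,4S)-3,4-epoxy-6-ethynyl-2,2-dimethyl-3,4-dihydro-2H-chromen-8-yl N,N-diethylcarbamate
Conditions: (S,S)-Jacobsen Mn(III)(salen)Cl (5 mol%), mCPBA, NMO, CH2Cl2, -78 °C
Reagents that add atoms: mCPBA (3-chloroperoxybenzoic acid), OOC(=O)c1cccc(Cl)c1
Why: Jacobsen–Katsuki epoxidation, for which 2,2-dimethylchromenes are the best substrate class, adds oxygen to one face of the cis-alkene and so sets C3 (S) and C4 (S) together, while the alkyne and carbamate are inert to the Mn-oxo species at -78 °C.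

**Step 5**
Reactants: 9 (3S,4S)-3,4-epoxy-6-ethynyl-2,2-dimethyl-3,4-dihydro-2H-chromen-8-yl N,N-diethylcarbamate
Product: 10 (3S)-6-ethynyl-2,2-dimethyl-3,4-dihydro-2H-chromene-3,8-diol
Conditions: LiAlH4, THF, 0 to 50 °C; Fieser work-up
Reagents that add atoms: none
Why: Hydride opens the epoxide by SN2 attack at the benzylic C4 (C3 is neopentyl-like beside the quaternary C2), so the C3–O bond and its S configuration are kept, and the same reagent reduces the aryl carbamate off to free the 8-OH (regioselective reductive epoxide opening plus reductive carbamate cleavage).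

**Step 6**
Reactants: 10 (3S)-6-ethynyl-2,2-dimethyl-3,4-dihydro-2H-chromene-3,8-diol; 11 2,4-dihydroxybenzaldehyde
Product: 12 (E)-1-(2,4-dihydroxyphenyl)-3-[(3S)-3,8-dihydroxy-2,2-dimethyl-3,4-dihydro-2H-chromen-6-yl]prop-2-en-1-one
Conditions: [Rh(cod)Cl]2 (2.5 mol%), dppf (5 mol%), Na2CO3 (10 mol%), 1,4-dioxane, 90 °C, Ar; 11 in 1.5-fold excess
Reagents that add atoms: none
Why: Rh(I)-catalysed chelation-assisted alkyne hydroacylation of a salicylaldehyde, in which phenoxide-directed oxidative addition of the formyl C–H turns the normally electrophilic aldehyde carbon of 11 into an acyl–Rh(III) hydride (an acyl anion equivalent), whose syn hydrometalation of the alkyne with Rh on the terminal carbon and C–C reductive elimination give the linear (E)-enone without protecting groups and without touching C3.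

**Compound list**
1 | 3,4-dihydroxybenzaldehyde | O=Cc1ccc(O)c(O)c1 | starting material
2 | 3-chloro-3-methylbut-1-yne | CC(C)(Cl)C#C | starting material
3 | 3-hydroxy-4-[(2-methylbut-3-yn-2-yl)oxy]benzaldehyde | O=Cc1ccc(OC(C)(C)C#C)c(O)c1 | intermediate
4 | 5-formyl-2-[(2-methylbut-3-yn-2-yl)oxy]phenyl N,N-diethylcarbamate | CCN(CC)C(=O)Oc1cc(C=O)ccc1OC(C)(C)C#C | intermediate
5 | 5-formyl-2-hydroxy-3-(3-methylbuta-1,2-dien-1-yl)phenyl N,N-diethylcarbamate | CCN(CC)C(=O)Oc1cc(C=O)cc(C=C=C(C)C)c1O | intermediate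
6 | 3-formyl-5-(3-methylbut-2-en-1-ylidene)-6-oxocyclohexa-1,3-dien-1-yl N,N-diethylcarbamate (exocyclic alkene geometry not specified) | CCN(CC)C(=O)OC1=CC(C=O)=CC(=CC=C(C)C)C1=O | intermediate
7 | 6-formyl-2,2-dimethyl-2H-chromen-8-yl N,N-diethylcarbamate | CCN(CC)C(=O)Oc1cc(C=O)cc2C=CC(C)(C)Oc12 | intermediate
8 | 6-ethynyl-2,2-dimethyl-2H-chromen-8-yl N,N-diethylcarbamate | CCN(CC)C(=O)Oc1cc(C#C)cc2C=CC(C)(C)Oc12 | intermediate
9 | (3S,4S)-3,4-epoxy-6-ethynyl-2,2-dimethyl-3,4-dihydro-2H-chromen-8-yl N,N-diethylcarbamate | CC1(C)Oc2c(OC(=O)N(CC)CC)cc(C#C)cc2[C@@H]3O[C@H]13 | intermediate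
10 | (3S)-6-ethynyl-2,2-dimethyl-3,4-dihydro-2H-chromene-3,8-diol | CC1(C)Oc2c(O)cc(C#C)cc2C[C@@H]1O | intermediate
11 | 2,4-dihydroxybenzaldehyde | O=Cc1ccc(O)cc1O | starting material
12 | (E)-1-(2,4-dihydroxyphenyl)-3-[(3S)-3,8-dihydroxy-2,2-dimethyl-3,4-dihydro-2H-chromen-6-yl]prop-2-en-1-one | CC1(C)Oc2c(O)cc(/C=C/C(=O)c3ccc(O)cc3O)cc2C[C@@H]1O | target

**Totals**
Total step count: 6. Longest linear sequence: 6 (1 to 12; 11 enters in the last step).

**Three steps most likely to fail**

Step 6 (hydroacylation). This reaction type is known for salicylaldehydes, but this polyphenolic pair is untested. The risks are the branched 1,1-disubstituted enone regioisomer, alkyne oligomerisation, interference by the 4-phenoxide of 11, and oxa-Michael closure to the flavanone. The fallback sets out from 10 (with 11) and comes back at 12. Markovnikov hydrosulfonylation of the alkyne of 10 with 4-methylbenzenesulfinic acid (Pd(PPh3)4 cat.) gives (3S)-2,2-dimethyl-6-[1-(4-methylbenzenesulfonyl)ethenyl]-3,4-dihydro-2H-chromene-3,8-diol F1. A thiazolium-carbene Stetter reaction (Et3N, EtOH, 70 °C) then adds the Breslow intermediate of 11 to the unsubstituted CH2 terminus of F1 and gives 1-(2,4-dihydroxyphenyl)-3-[(3S)-3,8-dihydroxy-2,2-dimethyl-3,4-dihydro-2H-chromen-6-yl]-3-(4-methylbenzenesulfonyl)propan-1-one F2 as a mixture of epimers at the sulfonyl carbon. DBU then expels sulfinate (E1cB) to give 12 with fixed connectivity.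

Step 4 (asymmetric epoxidation). The risks are lower ee with the 8-carbamoyloxy/6-ethynyl pattern, or the wrong sense of induction. The fallback sets out from 8 and comes back at 10. Buffered mCPBA gives racemic 3,4-epoxy-6-ethynyl-2,2-dimethyl-3,4-dihydro-2H-chromen-8-yl N,N-diethylcarbamate F3. Lewis-acid Meinwald rearrangement (cat. ZnI2, 1,2-hydride shift to the benzylic cation) gives 6-ethynyl-2,2-dimethyl-3-oxo-3,4-dihydro-2H-chromen-8-yl N,N-diethylcarbamate F4. Enantioselective ketone reduction ((R)-Me-CBS with catecholborane at -78 °C, or an (S)-selective ketoreductase) sets C3 and gives (3S)-6-ethynyl-3-hydroxy-2,2-dimethyl-3,4-dihydro-2H-chromen-8-yl N,N-diethylcarbamate F5. LiAlH4 then removes the carbamate to give 10.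

Step 1 (regioselective tertiary propargylation of a catechol, telescoped with carbamoylation). The risks are 3-O or bis-alkylation and cyclisation of the free 3-OH onto the alkyne. The fallback sets out from 1 and comes back at 7, bypassing 4 and step 2. The dianion of 1 (NaH, 2.2 equiv, DMF, 0 °C) reacts at its more nucleophilic 3-oxygen with one equivalent of N,N-diethylcarbamoyl chloride to give 5-formyl-2-hydroxyphenyl N,N-diethylcarbamate F6. Phenylboronic acid-templated ortho-specific condensation of F6 with 3-methylbut-2-enal (AcOH, toluene, reflux, Dean–Stark) then builds the chromene 7 directly through the ortho-quinone methide and oxa-6π closure.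

**Further compounds**
F1 | step 6 | (3S)-2,2-dimethyl-6-[1-(4-methylbenzenesulfonyl)ethenyl]-3,4-dihydro-2H-chromene-3,8-diol | CC1(C)Oc2c(O)cc(C(=C)S(=O)(=O)c3ccc(C)cc3)cc2C[C@@H]1O
F2 | step 6 | 1-(2,4-dihydroxyphenyl)-3-[(3S)-3,8-dihydroxy-2,2-dimethyl-3,4-dihydro-2H-chromen-6-yl]-3-(4-methylbenzenesulfonyl)propan-1-one (epimer mixture at the sulfonyl carbon) | CC1(C)Oc2c(O)cc(C(CC(=O)c3ccc(O)cc3O)S(=O)(=O)c3ccc(C)cc3)cc2C[C@@H]1O
F3 | step 4 | racemic 3,4-epoxy-6-ethynyl-2,2-dimethyl-3,4-dihydro-2H-chromen-8-yl N,N-diethylcarbamate | CC1(C)Oc2c(OC(=O)N(CC)CC)cc(C#C)cc2C3OC13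
F4 | step 4 | 6-ethynyl-2,2-dimethyl-3-oxo-3,4-dihydro-2H-chromen-8-yl N,N-diethylcarbamate | CC1(C)Oc2c(OC(=O)N(CC)CC)cc(C#C)cc2CC1=O
F5 | step 4 | (3S)-6-ethynyl-3-hydroxy-2,2-dimethyl-3,4-dihydro-2H-chromen-8-yl N,N-diethylcarbamate | CC1(C)Oc2c(OC(=O)N(CC)CC)cc(C#C)cc2C[C@@H]1O
F6 | step 1 | 5-formyl-2-hydroxyphenyl N,N-diethylcarbamate | CCN(CC)C(=O)Oc1cc(C=O)ccc1O
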